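**Plan**

- Retrosynthesis: the chain is cut at the (E)-CH=CH bond between the two C(CH3)= units nearest the ring (HWE), at the alkyne–C(CH3)= bond (Sonogashira) and at two vinyl–vinyl single bonds of the distal triene (Stille). The ring is cut at its CH2–C(CH3)2 bond and at its tetrasubstituted C=C bond.
- Enabling feature: in the cyclohexene, the quaternary C(CH3)2 and the alkyne-bearing sp2 carbon are the β- and α-carbons of an isopropylidene acceptor whose α-substituent (the first alkyne carbon, carried as a nitrile) is paired with a phosphonate. The ring CH2 next to the carbinol is a primary radical site, and the ring C(CH3)= carbon is a methyl ketone 1,4 to it.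
- Forward order: chlorohydrin ester 1 gives iodo ketone 6; radical addition, reduction to the carbanion and intramolecular HWE build the ring in one flask (step 6). The nitrile becomes the ethynyl group, the chain grows by Sonogashira coupling and an HWE union with trienyl phosphonate 32, and both silyl ethers are removed last.
- Stereochemistry: the only stereocentre is bought with ethyl (R)-4-chloro-3-hydroxybutanoate and is never touched. Alkene geometry comes from syn-carboalumination (two trisubstituted alkenes), the trans-distannane, an (E)-enol triflate coupled with retention, and an E-selective HWE.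

Key step: step 6

Remark on the chemistry: the target carbinol is (R) by CIP analysis (the CH2–C(CH3)2 branch outranks the CH2–C(CH3)= branch); silyl ether 22 and distannane 25 are taken as purchasable.

**Route**

Step 1
Reactants: 1 ethyl (R)-4-chloro-3-hydroxybutanoate
Product: 2 ethyl (R)-3-(tert-butyldimethylsilyloxy)-4-chlorobutanoate
Conditions: TBSCl, imidazole, DMF, 25 °C
Reagents that add atoms: tert-butyldimethylsilyl chloride, CC(C)(C)[Si](C)(C)Cl
Why: Standard silylation of a secondary alcohol should protect the carbinol without touching the stereocentre.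

Step 2
Reactants: 2 ethyl (R)-3-(tert-butyldimethylsilyloxy)-4-chlorobutanoate
Product: 3 (R)-3-(tert-butyldimethylsilyloxy)-4-chloro-N-methoxy-N-methylbutanamide
Conditions: MeNH(OMe)·HCl, iPrMgCl, THF, −20 to 0 °C
Reagents that add atoms: N,O-dimethylhydroxylamine hydrochloride, CNOC.Cl
Why: Direct aminolysis of the ester by the chloromagnesium amide (Weinreb amide formation) is fast at low temperature, where the primary chloride and the silyl ether should stay intact.

Step 3
Reactants: 3 (R)-3-(tert-butyldimethylsilyloxy)-4-chloro-N-methoxy-N-methylbutanamide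
Product: 5 (R)-4-(tert-butyldimethylsilyloxy)-5-chloropentan-2-one, via bromomagnesium hemiaminal chelate 4 (not isolated)
Conditions: MeMgBr, THF, 0 °C; aqueous NH4Cl
Reagents that add atoms: methylmagnesium bromide, C[Mg]Br
Why: Weinreb ketone synthesis; the chelated tetrahedral adduct should resist over-addition and release the methyl ketone only on work-up.

Step 4
Reactants: 5 (R)-4-(tert-butyldimethylsilyloxy)-5-chloropentan-2-one
Product: 6 (R)-4-(tert-butyldimethylsilyloxy)-5-iodopentan-2-one
Conditions: NaI (5 equiv), butan-2-one, reflux, dark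
Reagents that add atoms: sodium iodide, [Na+].[I-]
Why: Finkelstein exchange under neutral conditions should give the radical precursor without enolising the β-silyloxy ketone; the descriptor stays (R).

Step 5
Reactants: 7 acetone; 8 diethyl (cyanomethyl)phosphonate
Product: 9 diethyl (1-cyano-2-methylprop-1-en-1-yl)phosphonate
Conditions: TiCl4 (2 equiv), N-methylmorpholine (4 equiv), THF, 0 to 25 °C
Reagents that add atoms: none
Why: TiCl4-mediated Knoevenagel condensation is the standard way to condense a doubly activated methylene compound with a simple ketone and should give the tetrasubstituted acceptor.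

Step 6
Reactants: 6 (R)-4-(tert-butyldimethylsilyloxy)-5-iodopentan-2-one; 9 diethyl (1-cyano-2-methylprop-1-en-1-yl)phosphonate
Product: 11 (R)-4-(tert-butyldimethylsilyloxy)-2,6,6-trimethylcyclohex-1-ene-1-carbonitrile, via open-chain keto cyanophosphonate 10 (not isolated)
Conditions: 4CzIPN (1,2,3,5-tetrakis(carbazol-9-yl)-4,6-dicyanobenzene, 3 mol %), Et3N (3 equiv), 9 (3 equiv), MeCN (0.3 M), blue LEDs (450 nm), 25 °C; then Cs2CO3 (3 equiv), 50 °C, same flask
Reagents that add atoms: none
Why: Proposed new method: photoexcited 4CzIPN oxidises Et3N, the derived α-aminoalkyl radical abstracts iodine from 6 (halogen-atom transfer), and the primary carbon radical adds to the dimethyl-substituted β-carbon of 9, the only electrophilic alkene carbon because nitrile and phosphonate sit together on the α-carbon; the doubly stabilised adduct radical is reduced by the photocatalyst radical anion to the phosphonate carbanion (radical–polar crossover), which is held as its conjugate acid 10 by the ammonium salt until Cs2CO3 is added, whereupon intramolecular HWE olefination of the methyl ketone closes the ring. The closest known reaction types are the halogen-atom-transfer photoredox Giese addition of alkyl iodides, radical–polar crossover annulations that end in an anionic ring closure, and conjugate-addition-initiated intramolecular HWE reactions of vinylphosphonates; their merger on a fully substituted acceptor is what is new. The six-membered ring closes in the 6-exo-trig mode (carbanion carbon onto the ketone carbonyl), and syn-elimination of diethyl phosphate from the oxaphosphetane gives the tetrasubstituted ring alkene, which has no geometry to control. No stereocentre is created: the silyloxy carbon comes unchanged from 1 (a β-silyloxy radical does not fragment), and the phosphonate-bearing carbon of 10 becomes sp2. The step needs carbon–carbon bond formation at a hindered site to outrun reduction of the radical, which the double activation and the excess of 9 at high concentration should secure; the base is withheld until the iodide is consumed so that 3-exo-tet cyclopropane closure and E1cB loss of silanolate from the γ-iodo β-silyloxy ketone cannot compete.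

Step 7
Reactants: 11 (R)-4-(tert-butyldimethylsilyloxy)-2,6,6-trimethylcyclohex-1-ene-1-carbonitrile
Product: 13 (R)-4-(tert-butyldimethylsilyloxy)-2,6,6-trimethylcyclohex-1-ene-1-carbaldehyde, via N-aluminio aldimine 12 (not isolated)
Conditions: iBu2AlH (1.3 equiv), toluene, −78 to −20 °C; then aqueous tartaric acid, 0 °C
Reagents that add atoms: water, O
Why: Partial reduction of a nitrile by iBu2AlH should stop at the aluminated aldimine, which hydrolyses to the conjugated aldehyde on work-up.

Step 8
Reactants: 13 (R)-4-(tert-butyldimethylsilyloxy)-2,6,6-trimethylcyclohex-1-ene-1-carbaldehyde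
Product: 16 (R)-tert-butyl[(4-ethynyl-3,5,5-trimethylcyclohex-3-en-1-yl)oxy]dimethylsilane, via lithium alkoxide adduct 14 (not isolated), via diazoalkene 15 (not isolated)
Conditions: TMSCHN2, LiN(iPr)2, THF, −78 °C; then 13, −78 to 25 °C
Reagents that add atoms: (trimethylsilyl)diazomethane, C[Si](C)(C)C=[N+]=[N-]
Why: Colvin rearrangement: addition of the lithiated diazo reagent, Peterson-type loss of silanolate, loss of N2 and 1,2-hydrogen shift of the alkylidene carbene should give the terminal alkyne, and the fully substituted β-carbon blocks conjugate addition.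

Step 9
Reactants: 17 ethyl acetoacetate
Product: 18 ethyl (E)-3-(trifluoromethylsulfonyloxy)but-2-enoate
Conditions: Tf2O, aqueous Me4NOH, hexanes, 5 °C
Reagents that add atoms: trifluoromethanesulfonic anhydride, O=S(=O)(OS(=O)(=O)C(F)(F)F)C(F)(F)F
Why: O-triflation of the non-chelated tetramethylammonium enolate should give the (E)-enol triflate (triflate trans to the ester), which fixes the geometry of the first chain alkene.

Step 10
Reactants: 16 (R)-tert-butyl[(4-ethynyl-3,5,5-trimethylcyclohex-3-en-1-yl)oxy]dimethylsilane; 18 ethyl (E)-3-(trifluoromethylsulfonyloxy)but-2-enoate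
Product: 19 ethyl (E)-5-[(R)-4-(tert-butyldimethylsilyloxy)-2,6,6-trimethylcyclohex-1-en-1-yl]-3-methylpent-2-en-4-ynoate
Conditions: PdCl2(PPh3)2 (3 mol %), CuI (6 mol %), Et3N, THF, 25 °C
Reagents that add atoms: none
Why: Sonogashira coupling of an activated alkenyl triflate proceeds with retention, so the alkyne should end up trans to the ester.

Step 11
Reactants: 19 ethyl (E)-5-[(R)-4-(tert-butyldimethylsilyloxy)-2,6,6-trimethylcyclohex-1-en-1-yl]-3-methylpent-2-en-4-ynoate
Product: 20 (E)-5-[(R)-4-(tert-butyldimethylsilyloxy)-2,6,6-trimethylcyclohex-1-en-1-yl]-3-methylpent-2-en-4-yn-1-ol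
Conditions: iBu2AlH (2.2 equiv), CH2Cl2, −78 °C; aqueous potassium sodium tartrate
Reagents that add atoms: none
Why: 1,2-Reduction of a conjugated ester by iBu2AlH should give the allylic alcohol without touching the enyne.

Step 12
Reactants: 20 (E)-5-[(R)-4-(tert-butyldimethylsilyloxy)-2,6,6-trimethylcyclohex-1-en-1-yl]-3-methylpent-2-en-4-yn-1-ol
Product: 21 (E)-5-[(R)-4-(tert-butyldimethylsilyloxy)-2,6,6-trimethylcyclohex-1-en-1-yl]-3-methylpent-2-en-4-ynal
Conditions: MnO2 (excess), CH2Cl2, 25 °C, dark
Reagents that add atoms: none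
Why: Allylic oxidation with MnO2 is neutral and should give the enynal without isomerising the trisubstituted alkene.

Step 13
Reactants: 22 tert-butyldimethyl(pent-4-yn-1-yloxy)silane
Product: 24 (E)-tert-butyl[(5-iodo-4-methylpent-4-en-1-yl)oxy]dimethylsilane, via alkenyl(dimethyl)alane 23 (not isolated)
Conditions: AlMe3 (2 equiv), Cp2ZrCl2 (0.25 equiv), CH2Cl2, 0 to 25 °C; then I2, THF, −30 °C
Reagents that add atoms: trimethylaluminium, C[Al](C)C; iodine, II
Why: Zirconium-catalysed methylalumination (Negishi carboalumination) adds methyl and aluminium syn with methyl on the internal carbon, and iodinolysis with retention should give the (E)-iodide.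

Step 14
Reactants: 24 (E)-tert-butyl[(5-iodo-4-methylpent-4-en-1-yl)oxy]dimethylsilane; 25 (E)-1,2-bis(tributylstannyl)ethene
Product: 26 tert-butyldimethyl{[(4E,6E)-4-methyl-7-(tributylstannyl)hepta-4,6-dien-1-yl]oxy}silane
Conditions: 25 (3 equiv), PdCl2(MeCN)2 (5 mol %), DMF, 25 °C, dark
Reagents that add atoms: none
Why: Stille coupling with retention at both partners; the excess of the distannane linchpin should hold the reaction at mono-coupling and deliver the (E,E)-dienylstannane.

Step 15
Reactants: 27 prop-2-yn-1-ol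
Product: 29 (E)-3-iodo-2-methylprop-2-en-1-ol, via alkenylalane aluminium alkoxide 28 (not isolated)
Conditions: AlMe3 (3 equiv), Cp2ZrCl2 (0.25 equiv), CH2Cl2, 25 °C; then I2, THF, −30 °C
Reagents that add atoms: trimethylaluminium, C[Al](C)C; iodine, II
Why: The same syn-carboalumination and iodinolysis on the free propargylic alcohol should give the (E)-iodide with iodine cis to the new methyl group.

Step 16
Reactants: 29 (E)-3-iodo-2-methylprop-2-en-1-ol
Product: 30 (E)-3-bromo-1-iodo-2-methylprop-1-ene
Conditions: CBr4, PPh3, CH2Cl2, 0 °C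
Reagents that add atoms: tetrabromomethane, BrC(Br)(Br)Br
Why: Appel bromination of a primary allylic alcohol is mild and should leave the alkenyl iodide and its geometry untouched.

Step 17
Reactants: 30 (E)-3-bromo-1-iodo-2-methylprop-1-ene
Product: 31 diethyl (E)-(3-iodo-2-methylallyl)phosphonate
Conditions: P(OEt)3 (neat), 100 °C
Reagents that add atoms: triethyl phosphite, CCOP(OCC)OCC
Why: Michaelis–Arbuzov reaction occurs at the allylic bromide only, since an alkenyl iodide does not react with a phosphite without a metal catalyst.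

Step 18
Reactants: 26 tert-butyldimethyl{[(4E,6E)-4-methyl-7-(tributylstannyl)hepta-4,6-dien-1-yl]oxy}silane; 31 diethyl (E)-(3-iodo-2-methylallyl)phosphonate
Product: 32 diethyl [(2E,4E,6E)-10-(tert-butyldimethylsilyloxy)-2,7-dimethyldeca-2,4,6-trien-1-yl]phosphonate
Conditions: Pd2(dba)3 (2.5 mol %), AsPh3 (20 mol %), NMP, 25 to 40 °C, dark
Reagents that add atoms: none
Why: Stille coupling of an alkenyl iodide with an alkenylstannane under ligand-accelerated conditions should join the two units with retention to give the all-E triene.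

Step 19
Reactants: 21 (E)-5-[(R)-4-(tert-butyldimethylsilyloxy)-2,6,6-trimethylcyclohex-1-en-1-yl]-3-methylpent-2-en-4-ynal; 32 diethyl [(2E,4E,6E)-10-(tert-butyldimethylsilyloxy)-2,7-dimethyldeca-2,4,6-trien-1-yl]phosphonate
Product: 33 bis(tert-butyldimethylsilyl) ether of the target (ring (R), chain all-E)
Conditions: 32, NaN(SiMe3)2, THF, −78 °C; then 21, −78 to 0 °C, dark
Reagents that add atoms: none
Why: HWE olefination of an allylic-type phosphonate carbanion with a conjugated aldehyde should form the new disubstituted double bond E through the reversible, thermodynamically controlled addition.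

Step 20
Reactants: 33 bis(tert-butyldimethylsilyl) ether of the target
Product: 34 (1R)-4-[(3E,5E,7E,9E,11E)-15-hydroxy-3,7,12-trimethylpentadeca-3,5,7,9,11-pentaen-1-yn-1-yl]-3,5,5-trimethylcyclohex-3-en-1-ol
Conditions: Bu4NF (4 equiv), THF, 25 °C, argon, dim light
Reagents that add atoms: none
Why: Fluoride-induced desilylation should remove the primary and the secondary silyl ether together under conditions that do not isomerise the polyene.

**Compound list**

1 | ethyl (R)-4-chloro-3-hydroxybutanoate | ClC[C@H](O)CC(=O)OCC | starting material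
2 | ethyl (R)-3-(tert-butyldimethylsilyloxy)-4-chlorobutanoate | ClC[C@H](O[Si](C)(C)C(C)(C)C)CC(=O)OCC | intermediate
3 | (R)-3-(tert-butyldimethylsilyloxy)-4-chloro-N-methoxy-N-methylbutanamide | ClC[C@H](O[Si](C)(C)C(C)(C)C)CC(=O)N(C)OC | intermediate
4 | bromomagnesium hemiaminal chelate from 3 and MeMgBr (forms in the flask; new carbon undefined) | ClC[C@H](O[Si](C)(C)C(C)(C)C)CC(C)(O[Mg]Br)N(C)OC | intermediate
5 | (R)-4-(tert-butyldimethylsilyloxy)-5-chloropentan-2-one | ClC[C@H](O[Si](C)(C)C(C)(C)C)CC(C)=O | intermediate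
6 | (R)-4-(tert-butyldimethylsilyloxy)-5-iodopentan-2-one | IC[C@H](O[Si](C)(C)C(C)(C)C)CC(C)=O | intermediate
7 | acetone | CC(C)=O | starting material
8 | diethyl (cyanomethyl)phosphonate | CCOP(=O)(CC#N)OCC | starting material
9 | diethyl (1-cyano-2-methylprop-1-en-1-yl)phosphonate | CCOP(=O)(OCC)C(C#N)=C(C)C | intermediate
10 | diethyl [(4S)-4-(tert-butyldimethylsilyloxy)-1-cyano-2,2-dimethyl-6-oxoheptyl]phosphonate (forms in the flask; both configurations at the phosphonate carbon) | CCOP(=O)(OCC)C(C#N)C(C)(C)C[C@H](O[Si](C)(C)C(C)(C)C)CC(C)=O | intermediate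
11 | (R)-4-(tert-butyldimethylsilyloxy)-2,6,6-trimethylcyclohex-1-ene-1-carbonitrile | CC1=C(C#N)C(C)(C)C[C@H](O[Si](C)(C)C(C)(C)C)C1 | intermediate
12 | N-(diisobutylaluminio) aldimine of 13 (forms in the flask) | CC1=C(C=N[Al](CC(C)C)CC(C)C)C(C)(C)C[C@H](O[Si](C)(C)C(C)(C)C)C1 | intermediate
13 | (R)-4-(tert-butyldimethylsilyloxy)-2,6,6-trimethylcyclohex-1-ene-1-carbaldehyde | CC1=C(C=O)C(C)(C)C[C@H](O[Si](C)(C)C(C)(C)C)C1 | intermediate
14 | lithium alkoxide adduct of 13 with lithiated (trimethylsilyl)diazomethane (forms in the flask; carbinol carbon undefined) | CC1=C(C(O[Li])C(=[N+]=[N-])[Si](C)(C)C)C(C)(C)C[C@H](O[Si](C)(C)C(C)(C)C)C1 | intermediate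
15 | (R)-configured 1-diazoalkene from 14 (forms in the flask) | CC1=C(C=C=[N+]=[N-])C(C)(C)C[C@H](O[Si](C)(C)C(C)(C)C)C1 | intermediate
16 | (R)-tert-butyl[(4-ethynyl-3,5,5-trimethylcyclohex-3-en-1-yl)oxy]dimethylsilane | CC1=C(C#C)C(C)(C)C[C@H](O[Si](C)(C)C(C)(C)C)C1 | intermediate
17 | ethyl acetoacetate | CCOC(=O)CC(C)=O | starting material
18 | ethyl (E)-3-(trifluoromethylsulfonyloxy)but-2-enoate | CCOC(=O)/C=C(\C)OS(=O)(=O)C(F)(F)F | intermediate
19 | ethyl (E)-5-[(R)-4-(tert-butyldimethylsilyloxy)-2,6,6-trimethylcyclohex-1-en-1-yl]-3-methylpent-2-en-4-ynoate | CC1=C(C#C/C(C)=C/C(=O)OCC)C(C)(C)C[C@H](O[Si](C)(C)C(C)(C)C)C1 | intermediate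
20 | (E)-5-[(R)-4-(tert-butyldimethylsilyloxy)-2,6,6-trimethylcyclohex-1-en-1-yl]-3-methylpent-2-en-4-yn-1-ol | CC1=C(C#C/C(C)=C/CO)C(C)(C)C[C@H](O[Si](C)(C)C(C)(C)C)C1 | intermediate
21 | (E)-5-[(R)-4-(tert-butyldimethylsilyloxy)-2,6,6-trimethylcyclohex-1-en-1-yl]-3-methylpent-2-en-4-ynal | CC1=C(C#C/C(C)=C/C=O)C(C)(C)C[C@H](O[Si](C)(C)C(C)(C)C)C1 | intermediate
22 | tert-butyldimethyl(pent-4-yn-1-yloxy)silane | C#CCCCO[Si](C)(C)C(C)(C)C | starting material
23 | (E)-[5-(tert-butyldimethylsilyloxy)-2-methylpent-1-en-1-yl]dimethylalane (forms in the flask) | C[Al](C)/C=C(\C)CCCO[Si](C)(C)C(C)(C)C | intermediate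
24 | (E)-tert-butyl[(5-iodo-4-methylpent-4-en-1-yl)oxy]dimethylsilane | I/C=C(\C)CCCO[Si](C)(C)C(C)(C)C | intermediate
25 | (E)-1,2-bis(tributylstannyl)ethene | CCCC[Sn](CCCC)(CCCC)/C=C/[Sn](CCCC)(CCCC)CCCC | starting material
26 | tert-butyldimethyl{[(4E,6E)-4-methyl-7-(tributylstannyl)hepta-4,6-dien-1-yl]oxy}silane | CCCC[Sn](CCCC)(CCCC)/C=C/C=C(\C)CCCO[Si](C)(C)C(C)(C)C | intermediate
27 | prop-2-yn-1-ol | C#CCO | starting material
28 | (E)-alkenyl(dimethyl)alane dimethylaluminium alkoxide from 27 (forms in the flask) | C[Al](C)/C=C(\C)CO[Al](C)C | intermediate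
29 | (E)-3-iodo-2-methylprop-2-en-1-ol | I/C=C(\C)CO | intermediate
30 | (E)-3-bromo-1-iodo-2-methylprop-1-ene | I/C=C(\C)CBr | intermediate
31 | diethyl (E)-(3-iodo-2-methylallyl)phosphonate | CCOP(=O)(OCC)C/C(C)=C/I | intermediate
32 | diethyl [(2E,4E,6E)-10-(tert-butyldimethylsilyloxy)-2,7-dimethyldeca-2,4,6-trien-1-yl]phosphonate | CCOP(=O)(OCC)C/C(C)=C/C=C/C=C(\C)CCCO[Si](C)(C)C(C)(C)C | intermediate
33 | bis(tert-butyldimethylsilyl) ether of the target, ring (R), chain (3E,5E,7E,9E,11E) | CC1=C(C#C/C(C)=C/C=C/C(C)=C/C=C/C=C(\C)CCCO[Si](C)(C)C(C)(C)C)C(C)(C)C[C@H](O[Si](C)(C)C(C)(C)C)C1 | intermediate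
34 | (1R)-4-[(3E,5E,7E,9E,11E)-15-hydroxy-3,7,12-trimethylpentadeca-3,5,7,9,11-pentaen-1-yn-1-yl]-3,5,5-trimethylcyclohex-3-en-1-ol | CC1=C(C#C/C(C)=C/C=C/C(C)=C/C=C/C=C(\C)CCCO)C(C)(C)C[C@H](O)C1 | target

**Step count and risks**

Total steps: 20. Longest linear sequence: 12 (steps 1, 2, 3, 4, 6, 7, 8, 10, 11, 12, 19, 20).

Most likely to fail:

1. Step 6 (Proposed new method). The primary radical may be reduced by hydrogen-atom transfer faster than it adds to the fully substituted β-carbon of 9, or the hindered carbanion may fail to close onto the ketone. The fallback is polar, uses known chemistry, sets out from iodide 6 and returns at aldehyde 13. The ketone of 6 is protected with ethylene glycol and pyridinium p-toluenesulfonate to give (R)-tert-butyl{[1-iodo-3-(2-methyl-1,3-dioxolan-2-yl)propan-2-yl]oxy}dimethylsilane F1. F1 alkylates lithiated isobutyronitrile (LiN(iPr)2, THF/DMPU), which sets the quaternary carbon in (S)-4-(tert-butyldimethylsilyloxy)-2,2-dimethyl-5-(2-methyl-1,3-dioxolan-2-yl)pentanenitrile F2. Reduction with iBu2AlH and hydrolytic work-up gives the corresponding pentanal F3. Wittig methoxymethylenation with Ph3P=CHOMe gives the one-carbon-longer methyl enol ether F4. Dilute aqueous acid unmasks both carbonyl groups to (S)-5-(tert-butyldimethylsilyloxy)-3,3-dimethyl-7-oxooctanal F5. Piperidinium acetate then effects the enamine-mediated intramolecular aldol condensation (aldehyde α-carbon onto the methyl ketone) to 13, after which the route continues at step 8.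

2. Step 19. The delocalised carbanion of 32 may lose the E geometry of its methyl-bearing double bond, the new double bond may form as an E/Z mixture, and the enynal may degrade under base. The fallback moves the fragment union to a stereoretentive cross-coupling; it sets out from aldehyde 21 and returns at 33. HWE olefination of 21 with the small iodo phosphonate 31 (NaN(SiMe3)2, THF, −78 °C), whose anion is not spread over a polyene, gives tert-butyl{[(R)-4-((3E,5E,7E)-8-iodo-3,7-dimethylocta-3,5,7-trien-1-yn-1-yl)-3,5,5-trimethylcyclohex-3-en-1-yl]oxy}dimethylsilane F6. Stille coupling of F6 with dienylstannane 26 (Pd2(dba)3, AsPh3, NMP) then gives 33.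

3. Step 8. Addition to the hindered tetrasubstituted enal may be incomplete, or the alkylidene carbene may be diverted (C–H insertion, dimerisation) before the 1,2-hydrogen shift. The fallback brings in the second alkyne carbon as a methyl nucleophile; it sets out from nitrile 11 and returns at alkyne 16. MeLi addition and hydrolysis of the ketimine give (R)-1-[4-(tert-butyldimethylsilyloxy)-2,6,6-trimethylcyclohex-1-en-1-yl]ethan-1-one F7. The kinetic enolate (LiN(iPr)2, −78 °C) is trapped with ClP(O)(OEt)2 as the enol diethyl phosphate F8. Elimination with LiN(iPr)2 (2.2 equiv) gives 16.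

Further compounds
F1 | step 6 | (R)-tert-butyl{[1-iodo-3-(2-methyl-1,3-dioxolan-2-yl)propan-2-yl]oxy}dimethylsilane | IC[C@H](O[Si](C)(C)C(C)(C)C)CC1(C)OCCO1
F2 | step 6 | (S)-4-(tert-butyldimethylsilyloxy)-2,2-dimethyl-5-(2-methyl-1,3-dioxolan-2-yl)pentanenitrile | N#CC(C)(C)C[C@H](O[Si](C)(C)C(C)(C)C)CC1(C)OCCO1
F3 | step 6 | (S)-4-(tert-butyldimethylsilyloxy)-2,2-dimethyl-5-(2-methyl-1,3-dioxolan-2-yl)pentanal | O=CC(C)(C)C[C@H](O[Si](C)(C)C(C)(C)C)CC1(C)OCCO1
F4 | step 6 | (S)-tert-butyl{[6-methoxy-4,4-dimethyl-1-(2-methyl-1,3-dioxolan-2-yl)hex-5-en-2-yl]oxy}dimethylsilane (E/Z mixture) | COC=CC(C)(C)C[C@H](O[Si](C)(C)C(C)(C)C)CC1(C)OCCO1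
F5 | step 6 | (S)-5-(tert-butyldimethylsilyloxy)-3,3-dimethyl-7-oxooctanal | O=CCC(C)(C)C[C@H](O[Si](C)(C)C(C)(C)C)CC(C)=O
F6 | step 19 | tert-butyl{[(R)-4-((3E,5E,7E)-8-iodo-3,7-dimethylocta-3,5,7-trien-1-yn-1-yl)-3,5,5-trimethylcyclohex-3-en-1-yl]oxy}dimethylsilane | CC1=C(C#C/C(C)=C/C=C/C(C)=C/I)C(C)(C)C[C@H](O[Si](C)(C)C(C)(C)C)C1
F7 | step 8 | (R)-1-[4-(tert-butyldimethylsilyloxy)-2,6,6-trimethylcyclohex-1-en-1-yl]ethan-1-one | CC1=C(C(C)=O)C(C)(C)C[C@H](O[Si](C)(C)C(C)(C)C)C1
F8 | step 8 | (R)-1-[4-(tert-butyldimethylsilyloxy)-2,6,6-trimethylcyclohex-1-en-1-yl]vinyl diethyl phosphate | CC1=C(C(=C)OP(=O)(OCC)OCC)C(C)(C)C[C@H](O[Si](C)(C)C(C)(C)C)C1
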